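**Retrosynthetic overview**
1. The target is opened to the flat 8-ene-11,14-dione 23: conjugate hydration (C8-H, C9-OH) and Norrish–Yang closure of the C1–C11 bond are done last, so the cyclobutane and C1, C8, C9 and C11 are set by the bowl-shaped framework.
2. 23 comes from the 7-isopropenyl enedione 17: isopropenyl → 6,7-alkene → 6β,7β-epoxide → 6β-OAc/7α-OH.
3. Ring C of 17 is closed at C9–C11 by an intramolecular Nozaki–Hiyama–Kishi reaction, after C-acylation of decalone 4 at C8 with cyclopropane acid 9.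
4. Acid 9 (C12, C13, C15) comes from double alkylation of dioxolanyl acetate 5 with cyclic sulfate 6.
5. Decalone 4 (ring A built on ring B, C5/C10 cis) comes from a Diels–Alder reaction of (S)-carvone with silyloxydiene 2. Ring order: B (bought), A, C, cyclobutane.

Assumption: core carbons carry abietane locants (C3 ketone, C4 gem-dimethyl, C10 methyl, C13 spiro carbon, C15 = CH(CH3) and C16 = CH2 of the cyclopropane); β is the face of the C10 methyl and α the opposite face; 1, 3, 5 and 6 are bought.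

Step 1
Reactants: 1 4-methylpent-1-en-3-one
Product: 2 tert-butyl(dimethyl)[(4-methylpenta-1,3-dien-3-yl)oxy]silane
Conditions: TBSOTf, Et3N, Et2O, 0 °C
Reagents that add atoms: tert-butyldimethylsilyl trifluoromethanesulfonate, CC(C)(C)[Si](C)(C)OS(=O)(=O)C(F)(F)F
Why: Silyl enol ether formation at the only enolisable position gives the 2-silyloxydiene with a gem-dimethyl terminus.

Step 2
Reactants: 3 (S)-(+)-carvone; 2 tert-butyl(dimethyl)[(4-methylpenta-1,3-dien-3-yl)oxy]silane
Product: 4 cis-fused 3-silyloxy-4,4,10-trimethyl-7β-isopropenyl-decal-2-en-9-one (C5-H β and C10-CH3 β)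
Conditions: AlBr3/AlMe3 (10:1, 0.2 equiv), toluene/CH2Cl2, −5 °C → rt
Reagents that add atoms: none
Why: Lewis-acid-catalysed Diels–Alder cycloaddition in which the nucleophilic CMe2 terminus bonds to the enone β-carbon (C5) and the diene adds suprafacially anti to the isopropenyl group of carvone, so C5-H and the C10 methyl are set cis and in the right absolute sense.

Step 3
Reactants: 5 methyl 2-[(4R)-2,2-dimethyl-1,3-dioxolan-4-yl]acetate; 6 (4S)-4-methyl-1,3,2-dioxathiolane 2,2-dioxide
Product: 8 methyl (1S,2R)-1-[(4R)-2,2-dimethyl-1,3-dioxolan-4-yl]-2-methylcyclopropane-1-carboxylate, via lithium alkyl sulfate 7 (not isolated)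
Conditions: LiN(i-Pr)2 (1.05 equiv), THF/DMPU, −78 °C, then 6; LiN(i-Pr)2 (1.2 equiv), −78 → 0 °C
Reagents that add atoms: none
Why: Double enolate alkylation (SN2 at the primary sulfate carbon, then 3-exo-tet closure at the secondary carbon with inversion, giving C15 R), in which the lithium-chelated enolate closes anti to the dioxolane CH2O arm with the methyl on the ester side, setting C13.

Step 4
Reactants: 8 methyl (1S,2R)-1-[(4R)-2,2-dimethyl-1,3-dioxolan-4-yl]-2-methylcyclopropane-1-carboxylate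
Product: 9 (1S,2R)-1-[(4R)-2,2-dimethyl-1,3-dioxolan-4-yl]-2-methylcyclopropane-1-carboxylic acid
Conditions: LiOH·H2O, THF/MeOH/H2O, 50 °C; then 1 M HCl to pH 4, 0 °C
Reagents that add atoms: lithium hydroxide, [Li+].[OH-]
Why: Ester saponification under basic conditions leaves the acetonide and the non-enolisable quaternary centre untouched.

Step 5
Reactants: 9 (1S,2R)-1-[(4R)-2,2-dimethyl-1,3-dioxolan-4-yl]-2-methylcyclopropane-1-carboxylic acid; 4 cis-fused 3-silyloxy-4,4,10-trimethyl-7β-isopropenyl-decal-2-en-9-one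
Product: 11 chelated enol of the C8-acylated decalone (C8=C9-OH; C14 ketone bearing the cyclopropane), via acid chloride 10 (not isolated)
Conditions: 1-chloro-N,N,2-trimethylprop-1-en-1-amine, CH2Cl2, 0 °C; then 4, MgBr2·OEt2, i-Pr2NEt, CH2Cl2, rt
Reagents that add atoms: none
Why: Soft-enolisation C-acylation (crossed Claisen type) at C8, the only enolisable carbon while C3 is masked as its silyl enol ether, forms the C8–C14 bond.

Step 6
Reactants: 11 chelated enol of the C8-acylated decalone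
Product: 12 C9 enol triflate (C8=C9-OSO2CF3, C14 ketone)
Conditions: Tf2O, i-Pr2NEt, CH2Cl2, −78 °C
Reagents that add atoms: trifluoromethanesulfonic anhydride, O=S(=O)(OS(=O)(=O)C(F)(F)F)C(F)(F)F
Why: O-triflation of the endocyclic enol of the 2-acylcyclohexanone gives the β-triflyloxy enone, with C9 activated for coupling and the C14 acyl group held cis to it.

Step 7
Reactants: 12 C9 enol triflate
Product: 13 C3 ketone C9 enol triflate carrying the free (1R)-1,2-dihydroxyethyl group (C12-OH, C11-OH)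
Conditions: 1 M HCl, THF/H2O, rt
Reagents that add atoms: none
Why: Acid hydrolysis cleaves the acetonide and the silyl enol ether in one operation, while the vinyl triflate is stable to aqueous acid.

Step 8
Reactants: 13 C3 ketone C9 enol triflate diol
Product: 14 α-hydroxy aldehyde (C11 = CHO, C12-OH)
Conditions: TEMPO (0.1 equiv), PhI(OAc)2, CH2Cl2, rt; used crude
Reagents that add atoms: none
Why: Oxoammonium (TEMPO) oxidation is selective for the primary alcohol over the hindered secondary one.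

Step 9
Reactants: 14 α-hydroxy aldehyde
Product: 15 tricyclic 8-ene-3,14-dione 11,12-diol (12α-OH; both C11 epimers; 7β-isopropenyl; spiro-cyclopropane at C13)
Conditions: CrCl2 (6 equiv), NiCl2 (0.05 equiv), DMSO/THF, rt, high dilution
Reagents that add atoms: none
Why: Intramolecular Nozaki–Hiyama–Kishi reaction, in which the vinylchromium species formed from the triflate adds only to the aldehyde and closes ring C at C9–C11 with both ketones tolerated.

Step 10
Reactants: 15 tricyclic 11,12-diol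
Product: 16 12α-hydroxy-8-ene-3,11,14-trione
Conditions: MnO2 (excess), CH2Cl2, rt
Reagents that add atoms: none
Why: MnO2 oxidises only the allylic C11 alcohol, which removes the uncontrolled C11 centre and forms the enedione.

Step 11
Reactants: 16 12α-hydroxy-8-ene-3,11,14-trione
Product: 17 12α-acetoxy-7β-isopropenyl-8-ene-3,11,14-trione
Conditions: Ac2O, pyridine, DMAP (cat.), CH2Cl2, 0 °C
Reagents that add atoms: acetic anhydride, CC(=O)OC(C)=O
Why: Acetylation of the secondary alcohol under mild conditions blocks α-ketol isomerisation and keeps the bought C12 configuration.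

Step 12
Reactants: 17 12α-acetoxy-7β-isopropenyl-8-ene-3,11,14-trione
Product: 19 12α-acetoxy-6,8-diene-3,11,14-trione, via methoxy hydroperoxide 18 (not isolated)
Conditions: O3, MeOH/CH2Cl2, −78 °C; then FeSO4·7H2O, Cu(OAc)2·H2O, MeOH/H2O, −20 °C → rt
Reagents that add atoms: none
Why: Ozonolysis of the only electron-rich alkene followed by FeSO4/Cu(OAc)2 fragmentation (alkoxy radical β-scission, then oxidative loss of the only available β-hydrogen, at C6) turns the isopropenyl group into the 6,7-alkene.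

Step 13
Reactants: 19 12α-acetoxy-6,8-diene-3,11,14-trione
Product: 20 6β,7β-epoxide of 19
Conditions: dimethyldioxirane, acetone, 0 °C
Reagents that add atoms: dimethyldioxirane, CC1(C)OO1
Why: Neutral electrophilic epoxidation takes the more electron-rich disubstituted 6,7-alkene from the β face, because the α face is blocked by the gem-dimethyl carbon C4 on C5.

Step 14
Reactants: 20 6β,7β-epoxide
Product: 22 6β-acetoxy 7α-trifluoroacetate, via hydroxy trifluoroacetate 21 (not isolated)
Conditions: CF3CO2H, CH2Cl2, −20 °C; then pyridine, Ac2O, DMAP (cat.), 0 °C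
Reagents that add atoms: trifluoroacetic acid, OC(=O)C(F)(F)F; acetic anhydride, CC(=O)OC(C)=O
Why: Acid-mediated epoxide opening at the allylic, less hindered C7 with inversion gives the trans 6β-ol/7α-trifluoroacetate, and the free 6β-OH is then acetylated.

Step 15
Reactants: 22 6β-acetoxy 7α-trifluoroacetate
Product: 23 6β,12α-diacetoxy-7α-hydroxy-8-ene-3,11,14-trione
Conditions: NaHCO3 (0.2 equiv), MeOH, 0 °C
Reagents that add atoms: none
Why: Chemoselective methanolysis removes the far more electrophilic trifluoroacetate and leaves both acetates.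

Step 16
Reactants: 23 6β,12α-diacetoxy-7α-hydroxy-8-ene-3,11,14-trione
Product: 25 CNP0157858.3, via cyclobutanol enone 24 (not isolated)
Conditions: hν (405 nm), degassed MeCN, rt; then H2O, Et3N (cat.), rt
Reagents that add atoms: water, O
Why: Norrish–Yang photocyclisation (hydrogen transfer from C1 to the excited C11 carbonyl, then radical recombination) gives the cis-fused cyclobutanol (C1, C11), and oxa-Michael addition of water to the strained enone at C9 from the convex face, with C8 protonated on the same face, sets C9 and C8.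

**Compound list**
1 | 4-methylpent-1-en-3-one | CC(C)C(=O)C=C | starting material
2 | tert-butyl(dimethyl)[(4-methylpenta-1,3-dien-3-yl)oxy]silane | CC(C)=C(O[Si](C)(C)C(C)(C)C)C=C | intermediate
3 | (S)-(+)-carvone | CC1=CC[C@@H](CC1=O)C(C)=C | starting material
4 | 6-{[tert-butyl(dimethyl)silyl]oxy}-5,5,8a-trimethyl-3-(prop-1-en-2-yl)-3,4,4a,5,8,8a-hexahydronaphthalen-1(2H)-one, cis-fused, with 3-isopropenyl, 4a-H and 8a-CH3 on one face (core: C9 ketone, C10-CH3 β, C5-H β, C7-isopropenyl β) | C[C@]12CC=C(O[Si](C)(C)C(C)(C)C)C(C)(C)[C@H]1C[C@H](C(C)=C)CC2=O | intermediate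
5 | methyl 2-[(4R)-2,2-dimethyl-1,3-dioxolan-4-yl]acetate | COC(=O)C[C@@H]1COC(C)(C)O1 | starting material
6 | (4S)-4-methyl-1,3,2-dioxathiolane 2,2-dioxide | C[C@H]1COS(=O)(=O)O1 | starting material
7 | lithium (2S)-4-[(4R)-2,2-dimethyl-1,3-dioxolan-4-yl]-5-methoxy-5-oxopentan-2-yl sulfate (both C4 epimers) | COC(=O)C(C[C@H](C)OS(=O)(=O)[O-])[C@@H]1COC(C)(C)O1.[Li+] | intermediate
8 | methyl (1S,2R)-1-[(4R)-2,2-dimethyl-1,3-dioxolan-4-yl]-2-methylcyclopropane-1-carboxylate | COC(=O)[C@]1(C[C@H]1C)[C@@H]2COC(C)(C)O2 | intermediate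
9 | (1S,2R)-1-[(4R)-2,2-dimethyl-1,3-dioxolan-4-yl]-2-methylcyclopropane-1-carboxylic acid | OC(=O)[C@]1(C[C@H]1C)[C@@H]2COC(C)(C)O2 | intermediate
10 | (1S,2R)-1-[(4R)-2,2-dimethyl-1,3-dioxolan-4-yl]-2-methylcyclopropane-1-carbonyl chloride | ClC(=O)[C@]1(C[C@H]1C)[C@@H]2COC(C)(C)O2 | intermediate
11 | chelated enol of 4 acylated at C8 with the acyl group of 10 (C8=C9-OH, C14 ketone, C3 silyl enol ether, 7β-isopropenyl) | C[C@]12CC=C(O[Si](C)(C)C(C)(C)C)C(C)(C)[C@H]1C[C@H](C(C)=C)C(C(=O)[C@]3(C[C@H]3C)[C@@H]4COC(C)(C)O4)=C2O | intermediate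
12 | C9 enol triflate of 11 | C[C@]12CC=C(O[Si](C)(C)C(C)(C)C)C(C)(C)[C@H]1C[C@H](C(C)=C)C(C(=O)[C@]3(C[C@H]3C)[C@@H]4COC(C)(C)O4)=C2OS(=O)(=O)C(F)(F)F | intermediate
13 | C3 ketone C9 enol triflate with the (1R)-1,2-dihydroxyethyl group on the cyclopropane | C[C@]12CCC(=O)C(C)(C)[C@H]1C[C@H](C(C)=C)C(C(=O)[C@]3(C[C@H]3C)[C@@H](O)CO)=C2OS(=O)(=O)C(F)(F)F | intermediate
14 | C3 ketone C9 enol triflate with the (1R)-1-hydroxy-2-oxoethyl group on the cyclopropane | C[C@]12CCC(=O)C(C)(C)[C@H]1C[C@H](C(C)=C)C(C(=O)[C@]3(C[C@H]3C)[C@@H](O)C=O)=C2OS(=O)(=O)C(F)(F)F | intermediate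
15 | tricyclic 8-ene-3,14-dione 11,12-diol: 12α-OH, C11 epimers, 7β-isopropenyl, 5β-H, C13 spiro-cyclopropane with C15 on the α face and its CH3 on the C14 side | C=C(C)[C@H]1C[C@@H]2C(C)(C)C(=O)CC[C@]2(C)C3=C1C(=O)[C@]4(C[C@H]4C)[C@@H](O)C3O | intermediate
16 | 12α-hydroxy-8-ene-3,11,14-trione (otherwise as 15) | C=C(C)[C@H]1C[C@@H]2C(C)(C)C(=O)CC[C@]2(C)C3=C1C(=O)[C@]4(C[C@H]4C)[C@@H](O)C3=O | intermediate
17 | 12α-acetoxy-7β-isopropenyl-8-ene-3,11,14-trione | C=C(C)[C@H]1C[C@@H]2C(C)(C)C(=O)CC[C@]2(C)C3=C1C(=O)[C@]4(C[C@H]4C)[C@@H](OC(C)=O)C3=O | intermediate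
18 | 17 with the isopropenyl group replaced by C(CH3)(OCH3)OOH (epimers at that carbon) | COC(C)(OO)[C@H]1C[C@@H]2C(C)(C)C(=O)CC[C@]2(C)C3=C1C(=O)[C@]4(C[C@H]4C)[C@@H](OC(C)=O)C3=O | intermediate
19 | 12α-acetoxy-6,8-diene-3,11,14-trione | C1=C[C@@H]2C(C)(C)C(=O)CC[C@]2(C)C3=C1C(=O)[C@]4(C[C@H]4C)[C@@H](OC(C)=O)C3=O | intermediate
20 | 6β,7β-epoxy-12α-acetoxy-8-ene-3,11,14-trione | [C@H]12O[C@H]1[C@@H]3C(C)(C)C(=O)CC[C@]3(C)C4=C2C(=O)[C@]5(C[C@H]5C)[C@@H](OC(C)=O)C4=O | intermediate
21 | 12α-acetoxy-6β-hydroxy-7α-trifluoroacetoxy-8-ene-3,11,14-trione | O[C@@H]1[C@@H](OC(=O)C(F)(F)F)C2=C(C(=O)[C@H](OC(C)=O)[C@@]3(C[C@H]3C)C2=O)[C@@]4(C)CCC(=O)C(C)(C)[C@@H]14 | intermediate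
22 | 6β,12α-diacetoxy-7α-trifluoroacetoxy-8-ene-3,11,14-trione | CC(=O)O[C@@H]1[C@@H](OC(=O)C(F)(F)F)C2=C(C(=O)[C@H](OC(C)=O)[C@@]3(C[C@H]3C)C2=O)[C@@]4(C)CCC(=O)C(C)(C)[C@@H]14 | intermediate
23 | 6β,12α-diacetoxy-7α-hydroxy-8-ene-3,11,14-trione (5β-H, spiro-cyclopropane as in 15) | CC(=O)O[C@@H]1[C@@H](O)C2=C(C(=O)[C@H](OC(C)=O)[C@@]3(C[C@H]3C)C2=O)[C@@]4(C)CCC(=O)C(C)(C)[C@@H]14 | intermediate
24 | cyclobutanol from 23: C1–C11 bond, 11β-OH, 1β-H, C8=C9 enone with the C14 ketone | CC(=O)O[C@@H]1[C@@H](O)C=2C(=O)[C@]3(C[C@H]3C)[C@@H](OC(C)=O)[C@@]3(O)[C@H]4CC(=O)C(C)(C)[C@@H]1[C@@]4(C)C=23 | intermediate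
25 | CNP0157858.3 | CC(=O)O[C@@H]1[C@@H](O)[C@H]2C(=O)[C@]3(C[C@H]3C)[C@@H](OC(C)=O)[C@@]3(O)[C@H]4CC(=O)C(C)(C)[C@@H]1[C@@]4(C)[C@@]23O | target

**Step count and risks**
Total: 16 steps. Longest linear sequence: 14 steps (1 → 2 → 4 → 11 → … → 25; the branch 5 → 8 → 9 → 11 → … → 25 is equally long).

Most likely to fail:

Step 2, the hindered cycloaddition. The fallback sets out from 3 and 2 and builds ring A in two polar stages instead: TiCl4 in CH2Cl2 at −78 °C with aqueous work-up gives the Mukaiyama–Michael adduct, the 3,5-trans diketo enone F1. KH in THF then closes ring A by intramolecular Michael addition of the C10 enolate onto the vinyl ketone (only this mode gives a six-membered ring, cis-fused), and the C3 enolate so formed is trapped in the same flask with TBSCl. This comes back to the route at 4.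

Step 12, the radical fragmentation on the enedione. The fallback sets out from 17: ozonolysis in MeOH/CH2Cl2 followed by Ac2O, Et3N and DMAP (Criegee rearrangement, retention at C7) gives the allylic 7β-acetate F2. Pd(PPh3)4 with Et3N in hot dioxane then ionises the allylic acetate and eliminates toward C6. This comes back to the route at 19.

Step 16, the photocyclisation with in-flask hydration. The fallback sets out from 24, isolated after irradiation, and replaces the oxa-Michael addition with a conjugate borylation–oxidation: CuCl/NaOtBu (cat.), bis(pinacolato)diboron and MeOH in THF give the 9β-pinacolboronate F3, with boron delivered to C9 and the proton to C8 from the convex face. NaBO3·4H2O in THF/H2O then oxidises the C–B bond with retention. This comes back to the route at 25.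

**Further compounds**
F1 | step 2 | 2-methyl-3-(2-methyl-3-oxopent-4-en-2-yl)-5-(prop-1-en-2-yl)cyclohexan-1-one (3,5-trans; C2 epimers) | C=CC(=O)C(C)(C)[C@H]1C[C@H](C(C)=C)CC(=O)C1C
F2 | step 12 | 7β,12α-diacetoxy-8-ene-3,11,14-trione | CC(=O)O[C@H]1C[C@@H]2C(C)(C)C(=O)CC[C@]2(C)C3=C1C(=O)[C@]4(C[C@H]4C)[C@@H](OC(C)=O)C3=O
F3 | step 16 | 25 with the 9β-OH replaced by 4,4,5,5-tetramethyl-1,3,2-dioxaborolan-2-yl | CC(=O)O[C@@H]1[C@@H](O)[C@H]2C(=O)[C@]3(C[C@H]3C)[C@@H](OC(C)=O)[C@@]3(O)[C@H]4CC(=O)C(C)(C)[C@@H]1[C@@]4(C)[C@@]23B5OC(C)(C)C(C)(C)O5
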